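Ring A is numbered C1 (OMe), C2 (H), C3 (OH), C4 (4-hydroxybenzyl), C5 (CH2CH2–ring B), C6 (4-hydroxybenzyl); ring B is the 3-hydroxy-4-(4-hydroxybenzyl)phenyl ring.
Retrosynthesis: the five phenols are masked as benzyl ethers, and the chain CH2–ring B bond is cut to a ring A arylacetaldehyde and a ring B aryl Grignard reagent.
The neighbouring bonds C5–CH2 and C6–CH2Ar are then cut together: C6 lies beside the C1 methoxy group, so a C5–C6 aryne is polarised to take a ketoester carbon at C5 and its aroyl group at C6.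
The two remaining diarylmethane bonds (C4–benzyl, ring B–benzyl) go back to ortho-oxygenated benzaldehydes and one stock solution of 4-benzyloxyphenylmagnesium bromide, followed by ionic hydrogenation.
Forward: 2,4,6-trimethoxybenzaldehyde becomes the ring A silyl triflate, the aryne insertion loads C5 and C6, reduction gives the arylacetaldehyde, ring B is added, and hydrogenolysis finishes; no ring is built.
The target has no stereocentre; the carbinol centres formed on the way are racemic and are all removed.

Key step: step 10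

**Route**

Step 1
Reactants: 1 2,4,6-trimethoxybenzaldehyde
Product: 2 2,6-dihydroxy-4-methoxybenzaldehyde
Conditions: AlCl3 (5 equiv), CH2Cl2, 0 °C to reflux; aq. HCl
Reagents that add atoms: none
Why: Chelation-controlled Lewis acid demethylation, in which aluminium bound to the formyl oxygen activates only the two ortho methyl ethers, should leave the para methoxy group untouched, as in the known conversion of 2,6-dimethoxybenzaldehydes into 2,6-dihydroxybenzaldehydes.

Step 2
Reactants: 2 2,6-dihydroxy-4-methoxybenzaldehyde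
Product: 3 2-(benzyloxy)-6-hydroxy-4-methoxybenzaldehyde
Conditions: BnBr (1.0 equiv), K2CO3, DMF, rt
Reagents that add atoms: benzyl bromide, BrCc1ccccc1
Why: Williamson etherification should stop after one benzylation because the remaining hydroxyl becomes locked in a hydrogen bond to the aldehyde, the same effect that makes mono-alkylation of 2,6-dihydroxybenzaldehydes selective.

Step 3
Reactants: 4 4-(benzyloxy)bromobenzene
Product: 5 4-benzyloxyphenylmagnesium bromide (titrated THF solution kept under argon; one batch serves steps 4 and 15)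
Conditions: Mg turnings (I2 crystal), THF, 40 °C to reflux
Reagents that add atoms: magnesium, [Mg]
Why: Grignard reagent formation by insertion of magnesium into the aryl carbon–bromine bond is routine for para-alkoxy aryl bromides, and the benzyl ether is inert to the reagent, so a single titrated stock solution can supply both diarylcarbinol-forming additions.

Step 4
Reactants: 3 2-(benzyloxy)-6-hydroxy-4-methoxybenzaldehyde; 5 4-benzyloxyphenylmagnesium bromide
Product: 6 3-(benzyloxy)-2-[(4-benzyloxyphenyl)(hydroxy)methyl]-5-methoxyphenol (racemic)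
Conditions: 3 added to 5 (2.5 equiv), THF, 0 °C to rt; sat. aq. NH4Cl
Reagents that add atoms: none
Why: Grignard addition to a salicylaldehyde, in which the first equivalent deprotonates the phenol and the second adds to the chelated aldehyde; the new carbinol centre is racemic and is removed in step 5.

Step 5
Reactants: 6 3-(benzyloxy)-2-[(4-benzyloxyphenyl)(hydroxy)methyl]-5-methoxyphenol
Product: 7 3-(benzyloxy)-2-(4-benzyloxybenzyl)-5-methoxyphenol
Conditions: Et3SiH, TFA, CH2Cl2, 0 °C
Reagents that add atoms: none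
Why: Ionic hydrogenation, in which the doubly benzylic carbinol ionises readily to a cation stabilised by three ortho/para oxygen substituents and by the para-benzyloxyphenyl ring and is captured by silane hydride, under conditions that aryl benzyl ethers tolerate.

Step 6
Reactants: 7 3-(benzyloxy)-2-(4-benzyloxybenzyl)-5-methoxyphenol
Product: 8 3-(benzyloxy)-2-(4-benzyloxybenzyl)-5-methoxyphenyl N-isopropylcarbamate
Conditions: i-PrNCO, Et3N (cat.), CH2Cl2, rt
Reagents that add atoms: isopropyl isocyanate, CC(C)N=C=O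
Why: Base-catalysed addition of a phenol to an isocyanate gives the secondary carbamate, which serves as a strong ortho-directing group that can later be removed under mild conditions.

Step 7
Reactants: 8 3-(benzyloxy)-2-(4-benzyloxybenzyl)-5-methoxyphenyl N-isopropylcarbamate
Product: 12 3-(benzyloxy)-2-(4-benzyloxybenzyl)-5-methoxy-6-(trimethylsilyl)phenyl N-isopropylcarbamate, via N-TBS carbamate 9 (not isolated), via C6 aryllithium 10 (not isolated), via N-TBS C6-TMS carbamate 11 (not isolated)
Conditions: TBSOTf, TMEDA, Et2O, 0 °C to rt; n-BuLi, TMEDA, −78 °C; TMSCl, −78 °C to rt; aq. NaHSO4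
Reagents that add atoms: chlorotrimethylsilane, C[Si](C)(C)Cl
Why: Carbamate-directed ortho-metalation after transient N-silylation should lithiate the only ring position ortho to the carbamate, C6, which is further acidified by the flanking C1 methoxy group, and silyl quench followed by acidic work-up (loss of the N-silyl group) follows the established route to ortho-silyl aryl carbamates.

Step 8
Reactants: 12 3-(benzyloxy)-2-(4-benzyloxybenzyl)-5-methoxy-6-(trimethylsilyl)phenyl N-isopropylcarbamate
Product: 14 3-(benzyloxy)-2-(4-benzyloxybenzyl)-5-methoxy-6-(trimethylsilyl)phenyl trifluoromethanesulfonate, via silyl phenol 13 (not isolated)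
Conditions: Et2NH, DBU, MeCN, 40 °C; then PhNTf2, rt
Reagents that add atoms: N-phenylbis(trifluoromethanesulfonimide), O=S(=O)(N(c1ccccc1)S(=O)(=O)C(F)(F)F)C(F)(F)F
Why: The N–H carbamate should fragment by an E1cB path to the phenoxide and isopropyl isocyanate (scavenged by Et2NH), and the phenoxide is triflated in the same flask, the standard one-pot carbamate-to-triflate exchange used for silyl triflate aryne precursors.

Step 9
Reactants: 15 4'-(benzyloxy)acetophenone
Product: 16 methyl 3-(4-benzyloxyphenyl)-3-oxopropanoate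
Conditions: NaH, (MeO)2CO, THF, reflux; aq. HCl
Reagents that add atoms: dimethyl carbonate, COC(=O)OC
Why: Crossed Claisen condensation of the ketone enolate with dimethyl carbonate is driven by formation of the stabilised β-ketoester enolate.

Step 10
Reactants: 14 3-(benzyloxy)-2-(4-benzyloxybenzyl)-5-methoxy-6-(trimethylsilyl)phenyl trifluoromethanesulfonate; 16 methyl 3-(4-benzyloxyphenyl)-3-oxopropanoate
Product: 19 methyl 2-[3-(benzyloxy)-6-(4-benzyloxybenzoyl)-2-(4-benzyloxybenzyl)-5-methoxyphenyl]acetate, via aryne 17 (not isolated), via benzocyclobutenoxide 18 (not isolated)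
Conditions: CsF (2.5 equiv), 16 (1.5 equiv), MeCN, 80 °C
Reagents that add atoms: none
Why: Fluoride attacks silicon and triflate departs to unveil aryne 17 across C5–C6; the caesium enolate of 16 should add through carbon to C5, the terminus remote from the C1 methoxy group, because the resulting aryl anion at C6 lies in the ring plane beside the electron-withdrawing C–O bond. The C6 anion then adds to the adjacent aryl ketone by a 4-exo-trig closure to give benzocyclobutenoxide 18, whose strained ring opens by retro-aldol cleavage to an ester-stabilised benzylic anion that is protonated by further 16, so the enolate is regenerated. The closest known reaction is the acyl-alkylation of silyl-triflate-derived arynes by β-ketoesters, which proceeds with this sense of addition for 3-methoxybenzyne. The four-membered ring is transient, no ring is retained and no stereocentre is formed. The step needs attack at C5 over C6, which the methoxy-induced distortion of the aryne should secure against the modest bulk of the C4 benzyl CH2, and capture of the anion by the ketone over the ester, which the higher electrophilicity of the ketone should secure.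

Step 11
Reactants: 19 methyl 2-[3-(benzyloxy)-6-(4-benzyloxybenzoyl)-2-(4-benzyloxybenzyl)-5-methoxyphenyl]acetate
Product: 20 2-[3-(benzyloxy)-2-(4-benzyloxybenzyl)-6-[(4-benzyloxyphenyl)(hydroxy)methyl]-5-methoxyphenyl]ethanol (racemic)
Conditions: LiAlH4, THF, 0 °C to rt; aq. NaOH work-up
Reagents that add atoms: none
Why: Hydride reduction takes the ester to the primary alcohol and the hindered diaryl ketone to the carbinol in one operation, whatever lactonisation occurs between them on the way; the carbinol centre is racemic and is removed in step 12.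

Step 12
Reactants: 20 2-[3-(benzyloxy)-2-(4-benzyloxybenzyl)-6-[(4-benzyloxyphenyl)(hydroxy)methyl]-5-methoxyphenyl]ethanol
Product: 21 2-[3-(benzyloxy)-2,6-bis(4-benzyloxybenzyl)-5-methoxyphenyl]ethanol
Conditions: Et3SiH (excess), TFA, CH2Cl2, 0 °C to rt; then K2CO3, MeOH, rt
Reagents that add atoms: none
Why: Ionic hydrogenation is selective for the diaryl carbinol, whose cation is stabilised by the ortho methoxy, para benzyloxy and para-benzyloxyphenyl groups, while the primary alcohol cannot ionise; any isochroman formed by capture of the cation by the primary alcohol re-ionises in the acid, so hydride transfer is the only irreversible exit, and the basic methanol treatment frees the primary alcohol from any trifluoroacetate.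

Step 13
Reactants: 21 2-[3-(benzyloxy)-2,6-bis(4-benzyloxybenzyl)-5-methoxyphenyl]ethanol
Product: 22 2-[3-(benzyloxy)-2,6-bis(4-benzyloxybenzyl)-5-methoxyphenyl]acetaldehyde
Conditions: Dess–Martin periodinane, NaHCO3, CH2Cl2, 0 °C to rt
Reagents that add atoms: none
Why: Buffered Dess–Martin oxidation gives the arylacetaldehyde under neutral conditions without over-oxidation or enolisation; the aldehyde is used at once.

Step 14
Reactants: 23 4-bromo-2-hydroxybenzaldehyde
Product: 24 2-(benzyloxy)-4-bromobenzaldehyde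
Conditions: BnBr, K2CO3, DMF, rt
Reagents that add atoms: benzyl bromide, BrCc1ccccc1
Why: Williamson etherification of the acidic salicylaldehyde hydroxyl is routine and leaves the aryl bromide and aldehyde untouched.

Step 15
Reactants: 24 2-(benzyloxy)-4-bromobenzaldehyde; 5 4-benzyloxyphenylmagnesium bromide
Product: 25 (2-benzyloxy-4-bromophenyl)(4-benzyloxyphenyl)methanol (racemic)
Conditions: 5 (1.2 equiv, stock solution from step 3) added to 24, THF, 0 °C; sat. aq. NH4Cl
Reagents that add atoms: none
Why: Grignard addition to the aldehyde is much faster than any halogen–magnesium exchange at the aryl bromide; the racemic carbinol centre is removed in step 16.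

Step 16
Reactants: 25 (2-benzyloxy-4-bromophenyl)(4-benzyloxyphenyl)methanol
Product: 26 2-(benzyloxy)-1-(4-benzyloxybenzyl)-4-bromobenzene
Conditions: Et3SiH, TFA, CH2Cl2, 0 °C to rt
Reagents that add atoms: none
Why: Ionic hydrogenation of a diaryl carbinol whose cation is stabilised by an ortho and a para benzyloxy group; the aryl bromide is inert.

Step 17
Reactants: 22 2-[3-(benzyloxy)-2,6-bis(4-benzyloxybenzyl)-5-methoxyphenyl]acetaldehyde; 26 2-(benzyloxy)-1-(4-benzyloxybenzyl)-4-bromobenzene
Product: 28 1-[3-(benzyloxy)-4-(4-benzyloxybenzyl)phenyl]-2-[3-(benzyloxy)-2,6-bis(4-benzyloxybenzyl)-5-methoxyphenyl]ethanol (racemic), via ring B Grignard reagent 27 (not isolated)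
Conditions: 26, Mg turnings, THF, reflux; then 22, THF, −78 to 0 °C; sat. aq. NH4Cl
Reagents that add atoms: none
Why: Aryl Grignard addition to an arylacetaldehyde is the classical route to 1,2-diarylethanols, and the magnesium reagent at low temperature is chosen over the aryllithium to limit enolisation; the racemic carbinol centre is removed in step 18.

Step 18
Reactants: 28 1-[3-(benzyloxy)-4-(4-benzyloxybenzyl)phenyl]-2-[3-(benzyloxy)-2,6-bis(4-benzyloxybenzyl)-5-methoxyphenyl]ethanol
Product: 29 3-[2-[3-hydroxy-4-(4-hydroxybenzyl)phenyl]ethyl]-2,4-bis(4-hydroxybenzyl)-5-methoxyphenol (CNP0207338.0)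
Conditions: H2 (4 bar), Pd/C, HCl (cat.), MeOH–EtOAc, rt
Reagents that add atoms: none
Why: Palladium-catalysed hydrogenolysis should cleave the five O-benzyl ethers and, with acid assistance, the secondary benzylic C–OH bond, while the methyl ether and the diarylmethane CH2 groups are stable.

**Compound list**

1 | 2,4,6-trimethoxybenzaldehyde | COc1cc(OC)c(C=O)c(OC)c1 | starting material
2 | 2,6-dihydroxy-4-methoxybenzaldehyde | COc1cc(O)c(C=O)c(O)c1 | intermediate
3 | 2-(benzyloxy)-6-hydroxy-4-methoxybenzaldehyde | COc1cc(O)c(C=O)c(OCc2ccccc2)c1 | intermediate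
4 | 4-(benzyloxy)bromobenzene | Brc1ccc(OCc2ccccc2)cc1 | starting material
5 | 4-benzyloxyphenylmagnesium bromide | Br[Mg]c1ccc(OCc2ccccc2)cc1 | intermediate
6 | 3-(benzyloxy)-2-[(4-benzyloxyphenyl)(hydroxy)methyl]-5-methoxyphenol (racemic) | COc1cc(O)c(C(O)c2ccc(OCc3ccccc3)cc2)c(OCc2ccccc2)c1 | intermediate
7 | 3-(benzyloxy)-2-(4-benzyloxybenzyl)-5-methoxyphenol | COc1cc(O)c(Cc2ccc(OCc3ccccc3)cc2)c(OCc2ccccc2)c1 | intermediate
8 | 3-(benzyloxy)-2-(4-benzyloxybenzyl)-5-methoxyphenyl N-isopropylcarbamate | COc1cc(OC(=O)NC(C)C)c(Cc2ccc(OCc3ccccc3)cc2)c(OCc2ccccc2)c1 | intermediate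
9 | N-(tert-butyldimethylsilyl) derivative of carbamate 8 | COc1cc(OC(=O)N(C(C)C)[Si](C)(C)C(C)(C)C)c(Cc2ccc(OCc3ccccc3)cc2)c(OCc2ccccc2)c1 | intermediate
10 | C6-lithiated N-silyl carbamate (lithium between the carbamate oxygen and the methoxy group) | COc1cc(OCc2ccccc2)c(Cc2ccc(OCc3ccccc3)cc2)c(OC(=O)N(C(C)C)[Si](C)(C)C(C)(C)C)c1[Li] | intermediate
11 | N-(tert-butyldimethylsilyl) C6-trimethylsilyl carbamate | COc1cc(OCc2ccccc2)c(Cc2ccc(OCc3ccccc3)cc2)c(OC(=O)N(C(C)C)[Si](C)(C)C(C)(C)C)c1[Si](C)(C)C | intermediate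
12 | 3-(benzyloxy)-2-(4-benzyloxybenzyl)-5-methoxy-6-(trimethylsilyl)phenyl N-isopropylcarbamate | COc1cc(OCc2ccccc2)c(Cc2ccc(OCc3ccccc3)cc2)c(OC(=O)NC(C)C)c1[Si](C)(C)C | intermediate
13 | 3-(benzyloxy)-2-(4-benzyloxybenzyl)-5-methoxy-6-(trimethylsilyl)phenol | COc1cc(OCc2ccccc2)c(Cc2ccc(OCc3ccccc3)cc2)c(O)c1[Si](C)(C)C | intermediate
14 | 3-(benzyloxy)-2-(4-benzyloxybenzyl)-5-methoxy-6-(trimethylsilyl)phenyl trifluoromethanesulfonate | COc1cc(OCc2ccccc2)c(Cc2ccc(OCc3ccccc3)cc2)c(OS(=O)(=O)C(F)(F)F)c1[Si](C)(C)C | intermediate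
15 | 4'-(benzyloxy)acetophenone | CC(=O)c1ccc(OCc2ccccc2)cc1 | starting material
16 | methyl 3-(4-benzyloxyphenyl)-3-oxopropanoate | COC(=O)CC(=O)c1ccc(OCc2ccccc2)cc1 | intermediate
17 | 5-(benzyloxy)-6-(4-benzyloxybenzyl)-3-methoxybenzyne (triple bond between ring A C5 and C6) | COC1=CC(OCc2ccccc2)=C(Cc2ccc(OCc3ccccc3)cc2)C#C1 | intermediate
18 | caesium benzocyclobutenoxide (ring A C5 and C6 fused to CH(CO2Me)–C(O−)(4-benzyloxyphenyl); mixture of racemic diastereomers) | COC(=O)C1c2c(Cc3ccc(OCc4ccccc4)cc3)c(OCc3ccccc3)cc(OC)c2C1([O-])c1ccc(OCc2ccccc2)cc1.[Cs+] | intermediate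
19 | methyl 2-[3-(benzyloxy)-6-(4-benzyloxybenzoyl)-2-(4-benzyloxybenzyl)-5-methoxyphenyl]acetate | COC(=O)Cc1c(Cc2ccc(OCc3ccccc3)cc2)c(OCc2ccccc2)cc(OC)c1C(=O)c1ccc(OCc2ccccc2)cc1 | intermediate
20 | 2-[3-(benzyloxy)-2-(4-benzyloxybenzyl)-6-[(4-benzyloxyphenyl)(hydroxy)methyl]-5-methoxyphenyl]ethanol (racemic) | OCCc1c(Cc2ccc(OCc3ccccc3)cc2)c(OCc2ccccc2)cc(OC)c1C(O)c1ccc(OCc2ccccc2)cc1 | intermediate
21 | 2-[3-(benzyloxy)-2,6-bis(4-benzyloxybenzyl)-5-methoxyphenyl]ethanol | OCCc1c(Cc2ccc(OCc3ccccc3)cc2)c(OCc2ccccc2)cc(OC)c1Cc1ccc(OCc2ccccc2)cc1 | intermediate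
22 | 2-[3-(benzyloxy)-2,6-bis(4-benzyloxybenzyl)-5-methoxyphenyl]acetaldehyde | O=CCc1c(Cc2ccc(OCc3ccccc3)cc2)c(OCc2ccccc2)cc(OC)c1Cc1ccc(OCc2ccccc2)cc1 | intermediate
23 | 4-bromo-2-hydroxybenzaldehyde | O=Cc1ccc(Br)cc1O | starting material
24 | 2-(benzyloxy)-4-bromobenzaldehyde | O=Cc1ccc(Br)cc1OCc1ccccc1 | intermediate
25 | (2-benzyloxy-4-bromophenyl)(4-benzyloxyphenyl)methanol (racemic) | OC(c1ccc(OCc2ccccc2)cc1)c1ccc(Br)cc1OCc1ccccc1 | intermediate
26 | 2-(benzyloxy)-1-(4-benzyloxybenzyl)-4-bromobenzene | Brc1ccc(Cc2ccc(OCc3ccccc3)cc2)c(OCc2ccccc2)c1 | intermediate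
27 | 3-(benzyloxy)-4-(4-benzyloxybenzyl)phenylmagnesium bromide | Br[Mg]c1ccc(Cc2ccc(OCc3ccccc3)cc2)c(OCc2ccccc2)c1 | intermediate
28 | 1-[3-(benzyloxy)-4-(4-benzyloxybenzyl)phenyl]-2-[3-(benzyloxy)-2,6-bis(4-benzyloxybenzyl)-5-methoxyphenyl]ethanol (racemic) | COc1cc(OCc2ccccc2)c(Cc2ccc(OCc3ccccc3)cc2)c(CC(O)c2ccc(Cc3ccc(OCc4ccccc4)cc3)c(OCc3ccccc3)c2)c1Cc1ccc(OCc2ccccc2)cc1 | intermediate
29 | 3-[2-[3-hydroxy-4-(4-hydroxybenzyl)phenyl]ethyl]-2,4-bis(4-hydroxybenzyl)-5-methoxyphenol (CNP0207338.0) | COc1cc(O)c(Cc2ccc(O)cc2)c(CCc2ccc(Cc3ccc(O)cc3)c(O)c2)c1Cc1ccc(O)cc1 | target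

**Step count and risks**

Total step count: 18. Longest linear sequence: 13 steps (steps 1, 2, 4–8, 10–13, 17, 18).

Steps most likely to fail:

1. Step 10 (aryne acyl-alkylation). The C4 benzyl group crowds C5 and may erode the methoxy-directed regiochemistry of enolate addition. The C6 aryl anion may also be protonated before it closes onto the ketone, which would give simple α-arylation without acyl transfer.
Fallback, setting out from 14 and returning at 21: ICl in CH2Cl2 at −78 °C should exchange the silyl group for iodine by ipso-substitution to give 3-(benzyloxy)-2-(4-benzyloxybenzyl)-6-iodo-5-methoxyphenyl trifluoromethanesulfonate F1. Negishi coupling at the carbon–iodine bond with (4-benzyloxybenzyl)zinc chloride (from the benzyl chloride and Zn dust) under Pd(PPh3)4, a zerovalent palladium catalyst, in THF should give 3-(benzyloxy)-2,6-bis(4-benzyloxybenzyl)-5-methoxyphenyl trifluoromethanesulfonate F2. Suzuki–Miyaura vinylation of the triflate with CH2=CHBF3K, Pd(OAc)2, SPhos and Cs2CO3 in THF–water should give 3-(benzyloxy)-2,6-bis(4-benzyloxybenzyl)-5-methoxystyrene F3. Hydroboration with 9-BBN followed by NaOH/H2O2 should deliver alcohol 21, bypassing steps 10–12.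

2. Step 7 (directed ortho-silylation). Deprotonation may compete at the doubly benzylic CH2 beside the carbamate or at a benzyl ether methylene (followed by [1,2]-Wittig shift) in place of ring lithiation at C6.
Fallback, setting out from 7 and returning at 14: amine-mediated ortho-selective bromination (NBS, catalytic i-Pr2NH, CH2Cl2) should give 3-(benzyloxy)-2-(4-benzyloxybenzyl)-6-bromo-5-methoxyphenol F4. Silylation with hexamethyldisilazane should give [3-(benzyloxy)-2-(4-benzyloxybenzyl)-6-bromo-5-methoxyphenoxy]trimethylsilane F5. Bromine–lithium exchange with n-BuLi in THF at −78 °C triggers the oxygen-to-carbon silyl shift (retro-Brook rearrangement), and the resulting lithium phenoxide is trapped with Tf2O to give silyl triflate 14 without any carbon–hydrogen deprotonation.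

3. Step 17 (Grignard addition to the arylacetaldehyde). The basic aryl Grignard reagent may enolise the hindered arylacetaldehyde, leading to recovered aldehyde and aldol self-condensation.
Fallback, setting out from 21 and returning at 29: Appel bromination (CBr4, PPh3, CH2Cl2) should give 1-(benzyloxy)-2,4-bis(4-benzyloxybenzyl)-3-(2-bromoethyl)-5-methoxybenzene F6. Reductive cross-electrophile coupling with aryl bromide 26 (NiBr2·glyme as a divalent nickel precatalyst, 4,4'-di-tert-butyl-2,2'-bipyridine, Zn dust, NaI, DMA, 60 °C) should give the penta-O-benzyl ether of the target F7. Hydrogenolysis (H2, Pd/C, MeOH–EtOAc) then gives 29 with no carbinol to remove.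

Further compounds
F1 | step 10 | 3-(benzyloxy)-2-(4-benzyloxybenzyl)-6-iodo-5-methoxyphenyl trifluoromethanesulfonate | COc1cc(OCc2ccccc2)c(Cc2ccc(OCc3ccccc3)cc2)c(OS(=O)(=O)C(F)(F)F)c1I
F2 | step 10 | 3-(benzyloxy)-2,6-bis(4-benzyloxybenzyl)-5-methoxyphenyl trifluoromethanesulfonate | COc1cc(OCc2ccccc2)c(Cc2ccc(OCc3ccccc3)cc2)c(OS(=O)(=O)C(F)(F)F)c1Cc1ccc(OCc2ccccc2)cc1
F3 | step 10 | 3-(benzyloxy)-2,6-bis(4-benzyloxybenzyl)-5-methoxystyrene | C=Cc1c(Cc2ccc(OCc3ccccc3)cc2)c(OCc2ccccc2)cc(OC)c1Cc1ccc(OCc2ccccc2)cc1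
F4 | step 7 | 3-(benzyloxy)-2-(4-benzyloxybenzyl)-6-bromo-5-methoxyphenol | COc1cc(OCc2ccccc2)c(Cc2ccc(OCc3ccccc3)cc2)c(O)c1Br
F5 | step 7 | [3-(benzyloxy)-2-(4-benzyloxybenzyl)-6-bromo-5-methoxyphenoxy]trimethylsilane | COc1cc(OCc2ccccc2)c(Cc2ccc(OCc3ccccc3)cc2)c(O[Si](C)(C)C)c1Br
F6 | step 17 | 1-(benzyloxy)-2,4-bis(4-benzyloxybenzyl)-3-(2-bromoethyl)-5-methoxybenzene | BrCCc1c(Cc2ccc(OCc3ccccc3)cc2)c(OCc2ccccc2)cc(OC)c1Cc1ccc(OCc2ccccc2)cc1
F7 | step 17 | penta-O-benzyl ether of the target (1-(benzyloxy)-3-[2-[3-(benzyloxy)-4-(4-benzyloxybenzyl)phenyl]ethyl]-2,4-bis(4-benzyloxybenzyl)-5-methoxybenzene) | COc1cc(OCc2ccccc2)c(Cc2ccc(OCc3ccccc3)cc2)c(CCc2ccc(Cc3ccc(OCc4ccccc4)cc3)c(OCc3ccccc3)c2)c1Cc1ccc(OCc2ccccc2)cc1
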